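The hexasubstituted benzene ring is cut at C1–C6 and C2–C3 (C1 = benzylic carbon; Br on C2, C3, C6; OH on C4, C5). The key Diels–Alder step exploits the mirror-symmetric C3–C4(O)–C5(O)–C6 unit, a bis-enol of butane-2,3-dione, which as a bis(silyloxy)diene adds to an alkyne that becomes C1–C2, closing the carbocycle in one operation with no regiochemical issue. The dienophile is a tert-butyl ynoate carrying the pyrrolidinone-methyl group; its carboxyl ends on C2, para to the C5 hydroxyl, where bromine later replaces it. Dehydrogenation and acidolysis give the catechol acid; one bromination installs all three bromines.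

Key step: step 3

Remarks on the chemistry:
- Oxidation level: the cycloadduct of a 2,3-bis(silyloxy)diene and an alkyne is an enediol bis(silyl ether), two hydrogens richer than a catechol (ring core C6H8O2 against C6H6O2). Desilylation alone would give an acyloin, not an arene, so a two-electron oxidation (DDQ) is placed before the acidolysis.
- Ester choice: a tert-butyl ester is used so that acid alone frees the carboxylic acid together with both silyl groups. This avoids hydroxide treatment of an air-sensitive catecholate whose ester is deactivated by the para oxygen.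
- Stereochemistry: no compound in the route has a stereocentre or a stereogenic double bond.

Step 1
Reactants: 1 butane-2,3-dione
Product: 2 2,3-bis(trimethylsilyloxy)buta-1,3-diene
Conditions: TMSOTf (2.2 equiv), Et3N (2.6 equiv), Et2O, 0 °C to rt; decant from the ammonium triflate layer; distil under reduced pressure
Reagents that add atoms: trimethylsilyl trifluoromethanesulfonate, C[Si](C)(C)OS(=O)(=O)C(F)(F)F
Why: Twofold amine-mediated enolisation and O-silylation of the 1,2-diketone with a silyl triflate (standard silyl enol ether formation) should give the volatile, distillable diene without any stereochemical issue.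

Step 2
Reactants: 3 1-(prop-2-yn-1-yl)pyrrolidin-2-one; 4 di-tert-butyl dicarbonate
Product: 6 tert-butyl 4-(2-oxopyrrolidin-1-yl)but-2-ynoate, via lithium acetylide 5 (not isolated)
Conditions: LiN(SiMe3)2 (1.05 equiv), THF, –78 °C; then Boc2O (1.1 equiv), –78 to –20 °C; aq. NH4Cl
Reagents that add atoms: di-tert-butyl dicarbonate, CC(C)(C)OC(=O)OC(=O)OC(C)(C)C
Why: The alkyne C–H is the most acidic site, so the hindered amide base forms the acetylide selectively at low temperature, and C-acylation with the dicarbonate (alkoxycarbonylation of a metal acetylide) should give the ynoate before lactam enolisation or propargyl–allenyl isomerisation can compete.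

Step 3
Reactants: 2 2,3-bis(trimethylsilyloxy)buta-1,3-diene; 6 tert-butyl 4-(2-oxopyrrolidin-1-yl)but-2-ynoate
Product: 7 tert-butyl 2-[(2-oxopyrrolidin-1-yl)methyl]-4,5-bis(trimethylsilyloxy)cyclohexa-1,4-diene-1-carboxylate
Conditions: 2 (3 equiv), BHT (cat.), PhMe, sealed tube, 130–140 °C, argon; excess 2 removed under vacuum
Reagents that add atoms: none
Why: A concerted, thermally allowed suprafacial [π4s+π2s] cycloaddition of normal electron demand joins the diene termini to the two alkyne carbons, forming C1–C6 and C2–C3 together; the two silyloxy groups raise the diene HOMO, and the ester, helped by the inductively withdrawing propargylic lactam nitrogen, lowers the alkyne LUMO. The closest known reaction type is the Diels–Alder addition of 2,3-bis(trimethylsilyloxy)butadiene to acetylenic esters, which gives 4,5-bis(silyloxy)cyclohexa-1,4-dienes. The single ring, the six-membered carbocycle, is closed by intermolecular (4+2) annulation of a four-carbon and a two-carbon unit, both new bonds arising in the same step. No stereocentre is created, since C3 and C6 become methylene carbons and the adduct is achiral. The only selectivity needed is cycloaddition in preference to desilylation or polymerisation, because the diene is symmetric and either orientation gives the same adduct; strictly aprotic neutral conditions, excess diene and a radical inhibitor should secure this, and the unconjugated 1,4-diene product cannot add a second ynoate. Any thermal double-bond migration in the adduct would be harmless, because all isomers converge on the same arene in step 4.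

Step 4
Reactants: 7 tert-butyl 2-[(2-oxopyrrolidin-1-yl)methyl]-4,5-bis(trimethylsilyloxy)cyclohexa-1,4-diene-1-carboxylate
Product: 9 4,5-dihydroxy-2-[(2-oxopyrrolidin-1-yl)methyl]benzoic acid, via aryl bis(silyl ether) 8 (not isolated)
Conditions: DDQ (1.0 equiv), CH2Cl2, 0 °C to rt; filter; then TFA, H2O (5 equiv), 0 °C to rt
Reagents that add atoms: none
Why: DDQ abstracts hydride from a doubly allylic ring methylene to give an oxygen-stabilised cation that loses a proton (quinone dehydrogenation of a 1,4-cyclohexadiene to the arene), after which acid protodesilylates both aryl silyl ethers and cleaves the tert-butyl ester by loss of isobutene, the lactam being inert to both stages.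

Step 5
Reactants: 9 4,5-dihydroxy-2-[(2-oxopyrrolidin-1-yl)methyl]benzoic acid
Product: 11 1-[(2,3,6-tribromo-4,5-dihydroxyphenyl)methyl]pyrrolidin-2-one, via dibromo acid 10 (not isolated)
Conditions: Br2 (3.1 equiv), NaOAc (3.5 equiv), 80% aq. AcOH, 0 °C to rt; aq. Na2S2O4
Reagents that add atoms: bromine, BrBr
Why: Electrophilic aromatic bromination ortho to each hydroxyl (C3, C6) is followed by ipso attack of bromine at C2, para to the C5 hydroxyl, giving a 4-bromocyclohexadienone carboxylate that loses CO2 irreversibly (bromodecarboxylation of a 4-hydroxybenzoic acid), whereas ipso attack at C1 is unproductive because an N-acyliminium ion is a poor leaving group, and the dithionite work-up should return any ortho-quinone to the catechol.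

Compound list
1 | butane-2,3-dione | CC(=O)C(C)=O | starting material
2 | 2,3-bis(trimethylsilyloxy)buta-1,3-diene | C=C(O[Si](C)(C)C)C(=C)O[Si](C)(C)C | intermediate
3 | 1-(prop-2-yn-1-yl)pyrrolidin-2-one | C#CCN1CCCC1=O | starting material
4 | di-tert-butyl dicarbonate | CC(C)(C)OC(=O)OC(=O)OC(C)(C)C | starting material
5 | 1-(3-lithioprop-2-yn-1-yl)pyrrolidin-2-one (lithium acetylide of 3) | [Li]C#CCN1CCCC1=O | intermediate
6 | tert-butyl 4-(2-oxopyrrolidin-1-yl)but-2-ynoate | CC(C)(C)OC(=O)C#CCN1CCCC1=O | intermediate
7 | tert-butyl 2-[(2-oxopyrrolidin-1-yl)methyl]-4,5-bis(trimethylsilyloxy)cyclohexa-1,4-diene-1-carboxylate | CC(C)(C)OC(=O)C1=C(CN2CCCC2=O)CC(O[Si](C)(C)C)=C(O[Si](C)(C)C)C1 | intermediate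
8 | tert-butyl 2-[(2-oxopyrrolidin-1-yl)methyl]-4,5-bis(trimethylsilyloxy)benzoate | CC(C)(C)OC(=O)c1cc(O[Si](C)(C)C)c(O[Si](C)(C)C)cc1CN1CCCC1=O | intermediate
9 | 4,5-dihydroxy-2-[(2-oxopyrrolidin-1-yl)methyl]benzoic acid | O=C(O)c1cc(O)c(O)cc1CN1CCCC1=O | intermediate
10 | 3,6-dibromo-4,5-dihydroxy-2-[(2-oxopyrrolidin-1-yl)methyl]benzoic acid | O=C(O)c1c(Br)c(O)c(O)c(Br)c1CN1CCCC1=O | intermediate
11 | 1-[(2,3,6-tribromo-4,5-dihydroxyphenyl)methyl]pyrrolidin-2-one | O=C1CCCN1Cc1c(Br)c(O)c(O)c(Br)c1Br | target

Total step count: 5. Longest linear sequence: 4 steps (steps 2, 3, 4, 5 from compound 3; equally steps 1, 3, 4, 5 from compound 1).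

Steps most likely to fail

Step 3. The β-substituted ynoate may add so slowly that silyl loss, diene oligomerisation or thermal loss of isobutene from the ester outruns the cycloaddition. The fallback replaces the ester by a formyl group, a much stronger activator, and corrects the oxidation level afterwards. It sets out from 3: metalation as in step 2, formylation with DMF and inverse quench into aq. KH2PO4 should give 4-(2-oxopyrrolidin-1-yl)but-2-ynal F1. Cycloaddition of F1 with 2 in toluene at 60–80 °C should give 2-[(2-oxopyrrolidin-1-yl)methyl]-4,5-bis(trimethylsilyloxy)cyclohexa-1,4-diene-1-carbaldehyde F2. DDQ in CH2Cl2 then gives 2-[(2-oxopyrrolidin-1-yl)methyl]-4,5-bis(trimethylsilyloxy)benzaldehyde F3, and brief methanolysis with citric acid gives 4,5-dihydroxy-2-[(2-oxopyrrolidin-1-yl)methyl]benzaldehyde F4. Lindgren–Pinnick oxidation (NaClO2, NaH2PO4, 2-methylbut-2-ene, aq. t-BuOH, 0 °C), the scavenger shielding the catechol from hypochlorous acid, returns to the route at 9.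

Step 5. The catechol may be oxidised to the ortho-quinone and degraded in aqueous bromine, or the ipso substitution at the crowded C2 may stall once two bromines have deactivated the ring. The fallback removes the carboxyl as CO2 with hydrogen in its place and then brominates three C–H positions. It sets out from 9: protodecarboxylation (Cu2O cat., 1,10-phenanthroline, NMP–quinoline, 170 °C, argon), assisted by the para hydroxyl, should give 1-[(3,4-dihydroxyphenyl)methyl]pyrrolidin-2-one F7. Bromine (3 equiv) in AcOH at rt then substitutes the three free ring positions, two ortho and one para to a hydroxyl, and arrives at 11.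

Step 4. The silyl groups may be lost before dehydrogenation, leaving an acyloin that the quinone does not aromatise. Alternatively, liberated catechol may be over-oxidised, or the neighbouring carboxyl may displace the lactam during acidolysis. The fallback oxidises at the enediol carbons instead of abstracting ring hydride. It sets out from 7: Br2 (1.0 equiv) in CH2Cl2 at –78 °C, the known conversion of 1,2-bis(silyloxy)alkenes into 1,2-diones, should give tert-butyl 4,5-dioxo-2-[(2-oxopyrrolidin-1-yl)methyl]cyclohex-1-ene-1-carboxylate F5. On warming, F5 enolises twice toward C3 and C6 to give tert-butyl 4,5-dihydroxy-2-[(2-oxopyrrolidin-1-yl)methyl]benzoate F6. Short treatment with TFA in CH2Cl2 at 0 °C cleaves the ester and returns to the route at 9.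

Further compounds
F1 | step 3 | 4-(2-oxopyrrolidin-1-yl)but-2-ynal | O=CC#CCN1CCCC1=O
F2 | step 3 | 2-[(2-oxopyrrolidin-1-yl)methyl]-4,5-bis(trimethylsilyloxy)cyclohexa-1,4-diene-1-carbaldehyde | O=CC1=C(CN2CCCC2=O)CC(O[Si](C)(C)C)=C(O[Si](C)(C)C)C1
F3 | step 3 | 2-[(2-oxopyrrolidin-1-yl)methyl]-4,5-bis(trimethylsilyloxy)benzaldehyde | O=Cc1cc(O[Si](C)(C)C)c(O[Si](C)(C)C)cc1CN1CCCC1=O
F4 | step 3 | 4,5-dihydroxy-2-[(2-oxopyrrolidin-1-yl)methyl]benzaldehyde | O=Cc1cc(O)c(O)cc1CN1CCCC1=O
F5 | step 4 | tert-butyl 4,5-dioxo-2-[(2-oxopyrrolidin-1-yl)methyl]cyclohex-1-ene-1-carboxylate | CC(C)(C)OC(=O)C1=C(CN2CCCC2=O)CC(=O)C(=O)C1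
F6 | step 4 | tert-butyl 4,5-dihydroxy-2-[(2-oxopyrrolidin-1-yl)methyl]benzoate | CC(C)(C)OC(=O)c1cc(O)c(O)cc1CN1CCCC1=O
F7 | step 5 | 1-[(3,4-dihydroxyphenyl)methyl]pyrrolidin-2-one | O=C1CCCN1Cc1ccc(O)c(O)c1
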